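A small charge of substrate goes into each of four flasks that differ by temperature, and each is read after the same 5.0 min.

| setting | Wednesday's | Tuesday's | spring | dusk | winter | noon |
|---|---|---|---|---|---|---|
| substrate | 0.14 M | 0.22 M | 0.10 M | 0.10 M | 0.10 M | 0.10 M |
| first nucleophile | 0.090 M | 0.090 M | 0.0900 M | 0.0900 M | 0.0900 M | 0.0900 M |
| second nucleophile | 0.105 M | 0.105 M | 0.105 M | 0.105 M | 0.105 M | 0.105 M |
| temperature | 60 °C | 88 °C | 110 °C | 95 °C | 80 °C | 65 °C |
| remark | run made earlier | run made earlier |  |  |  |  |
| time |  |  | 5.0 min | 5.0 min | 5.0 min | 5.0 min |

| Wednesday's: time / min | Wednesday's: target / % | Tuesday's: time / min | Tuesday's: target / % |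
|---|---|---|---|
| 8.00 | 6.4 | 4.00 | 24.5 |
| 25.0 | 18.4 | 8.00 | 26.9 |
| 40.0 | 25.0 | 12.0 | 27.3 |
| 60.0 | 32.0 | 15.0 | 27.7 |

(each reading ± 0.3 percentage points)

- the numbers in the tables scatter with a standard deviation of 0.3 percentage points
- a reading or a percentage of target counts all its forms, free or not

1. the flask with the highest amount of target, in percent of the substrate charged ("all alike" if they lie within 1.5 percentage points) (spring / dusk / winter / noon / all alike)
2. final target, as a percentage of the substrate charged, in spring
3. final target, as a percentage of the substrate charged, in dusk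
4. final target, as a percentage of the substrate charged, in winter
5. final target, as a percentage of the substrate charged, in noon

The reckoning here reads one first-order clock from the two runs, assuming that target rises as substrate goes. In Tuesday's run at 88 °C, the gap to the last reading shrinks from 3.2 percentage points to 0.8 points in 4.00 min. That gives 0.347 min⁻¹, a rough reading: the smaller gap is 2.67 times the scatter. In Wednesday's run at 60 °C, the slope between the first two readings is 2.02 times that between the last two, which lie 33.5 min later, and this gives 0.0209 min⁻¹. Spreading their ratio evenly over the degrees gives 4.50, the step factor: the speed-up of the substrate's clock from one flask to the next hotter one. Noon's clock is then 0.0346 min⁻¹.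

The ladder runs from the fastest clock down, and each lifetime and share on it is reckoned from the step factor. Spring's substrate has a lifetime of 0.317 min, shorter than the time allowed. Dusk's lifetime is 1.43 min, and the clock leaves 3.03 % of its substrate at the end. Winter's lifetime is 6.42 min, and the clock leaves 45.9 % of its substrate. Noon's is 28.9 min, longer than the time allowed, and the clock leaves 84.1 % of noon's substrate, so 15.9 % is reckoned as used there. Target per substrate used reads 44.7 % at the end of Wednesday's run, above the 27.7 % at the end of Tuesday's, where the clock has used nearly all of the substrate, but those two runs differ in charge as well as in temperature. On the clock, spring can add the 3.03 % that dusk still holds, and winter has used 54.1 % against dusk's 97.0 %, so this reckoning picks dusk.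

The forecast also names dusk, with 14 % in spring, 31 % in dusk, 24 % in winter and 7.2 % in noon: “Dusk should be highest”.

The flasks give 19.4 % in spring, 27.8 % in dusk, 23.3 % in winter and 7.10 % in noon, so dusk holds most.

    first nucleophile ⇌ dormant form (K = 3.30, k = 6.81 × 10⁻⁴ s⁻¹, Ea = 108 kJ mol⁻¹, ΔH = 15.0 kJ mol⁻¹)
    second nucleophile + intermediate → other capture product (k = 0.737 L mol⁻¹ s⁻¹, Ea = 42.0 kJ mol⁻¹)
    intermediate → solvolysis product (k = 0.0538 s⁻¹, Ea = 106 kJ mol⁻¹)
    second nucleophile + target ⇌ idle adduct, settled at all times (K = 310 L mol⁻¹, ΔH = 37.0 kJ mol⁻¹)
    substrate → intermediate (k = 0.00286 s⁻¹, Ea = 109 kJ mol⁻¹)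
    first nucleophile + intermediate → target (k = 1.14 L mol⁻¹ s⁻¹, Ea = 49.0 kJ mol⁻¹)
    (constants at 80 °C)

Solvolysis product stands at 66.3 % in spring against 48.8 % in dusk. The time to the same partial conversion falls from 2.08 min in winter to 0.458 min in dusk, a factor of 4.54 beside the step factor 4.50. A neighbour of dusk at 70 °C lies a third of a step above noon, so the clock leaves 75.2 % of its substrate, and that flask held 74.8 % after 5.00 min.

The data are simulated for substances that don't exist.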